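**Plan**
- Retrosynthetic cuts: the butenolide is cut at C13=C14 and C16–O, back to a C13 methyl ester. Ring A (cyclopentane C1–C5) is cut at C4–C5 and C1–C2, back to a prenyl group on C1. Ring B (cycloheptane C1, C5–C10) is cut at C10–C1 and C5–C6, which removes C1–C5 as a ketene and leaves a cyclopentanone (C6–C10).
- Enabling feature: in ring B the C10 ketone and the C5 carbinol carbon stand 1,3 to each other across C1, so ring B is a masked cycloheptane-1,3-dione. A cyclopentanone enol ether (C10=C6) gives exactly this after [2+2] addition of a two-carbon ketene unit and scission of the old C10–C6 bond.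
- Forward order: carbocycle C6–C10 with the C8/C9 pair, two-carbon expansion to ring B, C1 prenylation and radical closure of ring A, then the butenolide from the ester arm.
- Stereochemistry: C8 comes from a ligand-controlled copper-catalysed conjugate methylation and C9 from a chiral-imine Michael addition anti to the C8 methyl. C3 comes from a Shi epoxidation, C5 from the radical closure (relayed from C3 and the C9 methyl), and C1 from equilibration to the trans-fused ketone.

Key step: step 4

Remark: terpenoid numbering is used (ring A = C1–C5; ring B = C1, C5–C10; methyls on C4, C4, C8, C9; side chain C11–C16 with C13 the substituted butenolide carbon, C15 the lactone carbonyl, C16 the OCH2); the SMILES is read as 1S,3R,5S,8R,9S, that is 5-OH, 3-OH and the C8 and C9 methyls on one face (β) and 1-H on the other (α), a trans ring fusion; it is assumed that this trans-fused C1 epimer is the thermodynamically preferred one.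

**Step 1**
Reactants: 1 2-methylcyclopent-2-en-1-one; 2 methylmagnesium bromide
Product: 4 (3R)-2,3-dimethylcyclopentan-1-one as a mixture of C2 epimers, via bromomagnesium enolate 3 (not isolated)
Conditions: MeMgBr, Cu(OTf)2 (3 mol %), chiral N-mesityl-N'-(1-hydroxy-4-methylpentan-2-yl)imidazolinium PF6 salt (4 mol %, antipode giving 3R), Et2O, −30 °C; then 1 M HCl
Reagents that add atoms: methylmagnesium bromide, C[Mg]Br
Why: Copper-catalysed asymmetric conjugate addition of a Grignard reagent to an α-substituted cyclic enone: the chiral NHC–copper complex selects the enone face and so sets C8 (R), whereas the C9 centre created when enolate 3 is protonated is of no consequence because step 2 passes through the enamine again.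

**Step 2**
Reactants: 4 (3R)-2,3-dimethylcyclopentan-1-one; 5 (S)-1-phenylethylamine; 6 methyl acrylate
Product: 9 methyl 3-[(1S,2R)-1,2-dimethyl-5-oxocyclopentyl]propanoate, via ketimine 7 (not isolated), via Michael adduct ketimine 8 (not isolated)
Conditions: (S)-PhCH(Me)NH2, TsOH (cat.), toluene, reflux (Dean–Stark); methyl acrylate, THF, 40 °C; 20% aq. AcOH, rt
Reagents that add atoms: methyl acrylate, C=CC(=O)OC; water, O
Why: Asymmetric Michael addition of a chiral imine through its more substituted secondary enamine tautomer (aza-ene-like transition state): bond formation occurs only at C9 and stops after one addition, the acrylate approaches anti to the C8 methyl, which is also the face that the (S)-amine selects in 2-methylcycloalkanone imines, so auxiliary and substrate control are matched in setting C9 (S) and any 8S material is turned into a separable diastereomer.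

**Step 3**
Reactants: 9 methyl 3-[(1S,2R)-1,2-dimethyl-5-oxocyclopentyl]propanoate
Product: 10 methyl 3-[(1S,5R)-1,5-dimethyl-2-(trimethylsilyloxy)cyclopent-2-en-1-yl]propanoate
Conditions: TMSOTf, Et3N, CH2Cl2, 0 °C
Reagents that add atoms: trimethylsilyl triflate, C[Si](C)(C)OS(=O)(=O)C(F)(F)F
Why: Soft enolisation with a silyl triflate and a tertiary amine silylates the ketone far faster than the ester and avoids a free enolate that could attack the ester arm, and since C9 is quaternary the enol ether can only be C10=C6.

**Step 4**
Reactants: 10 methyl 3-[(1S,5R)-1,5-dimethyl-2-(trimethylsilyloxy)cyclopent-2-en-1-yl]propanoate; 11 dichloroacetyl chloride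
Product: 15 methyl 3-[(1S,7R)-1,7-dimethyl-2,4-dioxocycloheptyl]propanoate, via dichloroketene 12 (not isolated), via dichlorocyclobutanone adduct 13 (not isolated), via dechlorinated silyloxycyclobutanone 14 (not isolated)
Conditions: Cl2CHCOCl (slow addition), Et3N, hexanes, rt; filter, concentrate; Zn dust, AcOH, i-PrOH–H2O, 80 °C
Reagents that add atoms: dichloroacetyl chloride, ClC(Cl)C(Cl)=O
Why: Et3N dehydrochlorinates 11 to dichloroketene 12, whose electrophilic carbonyl carbon (future C5) is attacked by the nucleophilic enol ether carbon C6 while the CCl2 carbon (future C1) closes onto the oxygen-bearing carbon C10 in an asynchronous [2+2] cycloaddition, giving the 1-silyloxy-7,7-dichlorobicyclo[3.2.0]heptan-6-one 13. Zinc in acetic acid then replaces both chlorines by hydrogen (14), and in the hot aqueous acid the silyl group is lost and the cyclobutanol undergoes retro-aldol cleavage of the shared C10–C6 bond to give dione 15. The closest known reaction type is the two-carbon ring expansion of 1-silyloxycyclopentenes to cycloheptane-1,3-diones by dichloroketene cycloaddition, reductive dechlorination and fragmentation. Ring B is thus closed not by an end-to-end cyclisation but by annulating a four-membered ring onto the five-membered one and breaking the zero bridge under release of strain. The two centres created at C6 and C10 in 13 are erased in the fragmentation, so facial selectivity does not matter, and C8 and C9 are not touched. Only regio- and chemoselectivity are needed: quaternary C9 fixes the position of the enol ether, ketene polarity fixes the orientation, the electron-rich alkene outcompetes the ester, and the small trimethylsilyl group together with slow ketene generation is chosen to offset the crowding beside C9.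

**Step 5**
Reactants: 15 methyl 3-[(1S,7R)-1,7-dimethyl-2,4-dioxocycloheptyl]propanoate; 16 prenyl bromide (1-bromo-3-methylbut-2-ene)
Product: 17 methyl 3-[(1S,7R)-1,7-dimethyl-3-(3-methylbut-2-en-1-yl)-2,4-dioxocycloheptyl]propanoate (terpenoid C1 labile)
Conditions: prenyl bromide (1.0 equiv), K2CO3, acetone, rt
Reagents that add atoms: prenyl bromide, CC(C)=CCBr
Why: Alkylation of a 1,3-dicarbonyl enolate with a soft allylic halide (SN2 at the primary terminus): C1 is by far the most acidic position, this weakly enolised seven-membered dione behaves like an open-chain β-diketone and reacts at carbon, one equivalent of bromide limits double alkylation, and the new C1 centre is labile and is fixed only in steps 7 and 8.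

**Step 6**
Reactants: 17 methyl 3-[(1S,7R)-1,7-dimethyl-3-(3-methylbut-2-en-1-yl)-2,4-dioxocycloheptyl]propanoate
Product: 18 methyl 3-[(1S,7R)-3-{[(2R)-3,3-dimethyloxiran-2-yl]methyl}-1,7-dimethyl-2,4-dioxocycloheptyl]propanoate
Conditions: D-fructose-derived ketone of the Shi epoxidation (1,2:4,5-di-O-isopropylidene-β-D-erythro-2,3-hexodiulo-2,6-pyranose, 1 equiv), Oxone (2 KHSO5·KHSO4·K2SO4), NaHCO3, MeCN–aq. Na2EDTA, pH about 8, 0 °C
Reagents that add atoms: potassium peroxymonosulfate (active part of Oxone), [K+].OOS(=O)(=O)[O-]
Why: Shi asymmetric epoxidation: the fructose-derived dioxirane attacks the only electron-rich alkene through the spiro transition state that gives R epoxides from trisubstituted olefins of this type, which sets C3 (R), and the bicarbonate-buffered protocol keeps the 2-alkyl-1,3-dione protonated so that enolate oxidation and attack of the enol oxygen on the epoxide are held back.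

**Step 7**
Reactants: 18 methyl 3-[(1S,7R)-3-{[(2R)-3,3-dimethyloxiran-2-yl]methyl}-1,7-dimethyl-2,4-dioxocycloheptyl]propanoate
Product: 20 methyl 3-[(2R,3aS,6R,7S,8aR)-2,3a-dihydroxy-3,3,6,7-tetramethyl-8-oxodecahydroazulen-7-yl]propanoate (cis-fused; terpenoid 1R,3R,5S,8R,9S), via bis(chlorotitanocene) dialkoxide 19 (not isolated)
Conditions: Cp2TiCl2 (2.5 equiv), Mn dust, THF, rt, slow addition of 18; then 1 M HCl
Reagents that add atoms: none
Why: Titanocene-mediated reductive epoxide opening with radical cyclisation onto a ketone, a known reaction of epoxy ketones: Cp2TiCl (trivalent titanium) cleaves the C4–O bond to the tertiary C4 radical, which adds 5-exo to the open C5 carbonyl rather than to the neopentyl C10 carbonyl, and a second Cp2TiCl captures the oxygen radical, while the short tether enforces a cis fusion, the axial C9 methyl shields the β face so that the labile C1 side chain reacts from the α face, and the bulky C3 titanoxy group takes the convex face, which together place the C5 oxygen β and cis to the C3 oxygen (5S) with C1 still R.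

**Step 8**
Reactants: 20 cis-fused diol ester
Product: 21 methyl 3-[(2R,3aS,6R,7S,8aS)-2,3a-dihydroxy-3,3,6,7-tetramethyl-8-oxodecahydroazulen-7-yl]propanoate (trans-fused; terpenoid 1S,3R,5S,8R,9S)
Conditions: NaOMe (0.2 equiv), MeOH, rt; AcOH quench
Reagents that add atoms: none
Why: Base-catalysed epimerisation through the C10 enolate, which can form only toward C1 because C9 is quaternary: the trans-fused hydroazulenone should be the more stable epimer since both fusion bonds become pseudo-equatorial and the 5-OH lies gauche to C10=O and can hydrogen-bond to it, methoxide is degenerate toward the methyl ester, and recovered 20 can be resubmitted.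

**Step 9**
Reactants: 21 trans-fused diol ester
Product: 23 3-[(2R,3aS,6R,7S,8aS)-2,3a-dihydroxy-3,3,6,7-tetramethyl-8-oxodecahydroazulen-7-yl]propanoic acid, via lithium carboxylate 22 (not isolated)
Conditions: LiOH, THF–H2O, 0 °C; then 1 M HCl to pH 3
Reagents that add atoms: lithium hydroxide, [Li+].[OH-]
Why: Saponification of an unhindered methyl ester, which is much faster than any attack on the neopentyl C10 ketone, while C1 already has its equilibrium configuration so that the base cannot scramble it.

**Step 10**
Reactants: 23 diol keto acid; 24 (trimethylsilyl)diazomethane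
Product: 26 (2R,3aS,6R,7S,8aS)-7-(4-diazo-3-oxobutyl)-2,3a-dihydroxy-3,3,6,7-tetramethyloctahydroazulen-8(1H)-one (diazoketone), via mixed carbonic anhydride 25 (not isolated)
Conditions: i-BuOCOCl, N-methylmorpholine, THF, −15 °C; TMSCHN2, MeCN, 0 °C to rt; aq. NaHCO3
Reagents that add atoms: (trimethylsilyl)diazomethane, C[Si](C)(C)C=[N+]=[N-]
Why: Acylation of a diazoalkane by a mixed carbonic anhydride (first stage of an Arndt–Eistert sequence): at low temperature the chloroformate reacts with the carboxylate and not with the secondary or tertiary alcohol, the diazo carbon attacks the acyl carbonyl, and silicon is lost to the departing carbonate, which adds C16.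

**Step 11**
Reactants: 26 diazoketone; 27 diethylphosphonoacetic acid
Product: 28 4-[(2R,3aS,6R,7S,8aS)-2,3a-dihydroxy-3,3,6,7-tetramethyl-8-oxodecahydroazulen-7-yl]-2-oxobutyl (diethoxyphosphoryl)acetate
Conditions: (EtO)2P(O)CH2CO2H (2 equiv), Rh2(OAc)4 (1 mol %), CH2Cl2, rt
Reagents that add atoms: diethylphosphonoacetic acid, CCOP(=O)(CC(=O)O)OCC
Why: Rhodium-carbenoid O–H insertion into a carboxylic acid: the acid, used in excess and far more acidic than the two alcohols, captures the carbenoid faster than they do and delivers the acyloxymethyl ketone that already carries C14, C15 and the phosphonate.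

**Step 12**
Reactants: 28 phosphonoacetoxy ketone
Product: 29 4-{2-[(2R,3aS,6R,7S,8aS)-2,3a-dihydroxy-3,3,6,7-tetramethyl-8-oxodecahydroazulen-7-yl]ethyl}furan-2(5H)-one (CNP0077405.1)
Conditions: LiCl, i-Pr2NEt, MeCN, rt
Reagents that add atoms: none
Why: Intramolecular Horner–Wadsworth–Emmons olefination under LiCl–amine conditions: the lithium-chelated phosphonoacetate is deprotonated by a weak amine base and attacks the adjacent C13 ketone in a five-membered closure that can only give the endocyclic alkene, and the mild base spares the β-hydroxy ketone.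

**Compound list**
1 | 2-methylcyclopent-2-en-1-one | CC1=CCCC1=O | starting material
2 | methylmagnesium bromide | C[Mg]Br | starting material
3 | bromomagnesium enolate of (3R)-2,3-dimethylcyclopentanone | C[C@@H]1CCC(O[Mg]Br)=C1C | intermediate
4 | (3R)-2,3-dimethylcyclopentan-1-one (C2 epimers) | C[C@@H]1CCC(=O)C1C | intermediate
5 | (S)-1-phenylethylamine | C[C@H](N)c1ccccc1 | starting material
6 | methyl acrylate | C=CC(=O)OC | starting material
7 | N-[(1S)-1-phenylethyl] ketimine of 4 | C[C@@H]1CCC(=N[C@@H](C)c2ccccc2)C1C | intermediate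
8 | N-[(1S)-1-phenylethyl] ketimine of 9 | C[C@@H]1CCC(=N[C@@H](C)c2ccccc2)[C@@]1(C)CCC(=O)OC | intermediate
9 | methyl 3-[(1S,2R)-1,2-dimethyl-5-oxocyclopentyl]propanoate | C[C@@H]1CCC(=O)[C@@]1(C)CCC(=O)OC | intermediate
10 | methyl 3-[(1S,5R)-1,5-dimethyl-2-(trimethylsilyloxy)cyclopent-2-en-1-yl]propanoate | C[C@@H]1CC=C(O[Si](C)(C)C)[C@@]1(C)CCC(=O)OC | intermediate
11 | dichloroacetyl chloride | ClC(Cl)C(Cl)=O | starting material
12 | dichloroketene | ClC(Cl)=C=O | intermediate
13 | methyl 3-[(2S,3R)-7,7-dichloro-2,3-dimethyl-6-oxo-1-(trimethylsilyloxy)bicyclo[3.2.0]heptan-2-yl]propanoate (cis-fused, face not defined) | C[C@@H]1CC2C(=O)C(Cl)(Cl)C2(O[Si](C)(C)C)[C@@]1(C)CCC(=O)OC | intermediate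
14 | methyl 3-[(2S,3R)-2,3-dimethyl-6-oxo-1-(trimethylsilyloxy)bicyclo[3.2.0]heptan-2-yl]propanoate | C[C@@H]1CC2C(=O)CC2(O[Si](C)(C)C)[C@@]1(C)CCC(=O)OC | intermediate
15 | methyl 3-[(1S,7R)-1,7-dimethyl-2,4-dioxocycloheptyl]propanoate | C[C@@H]1CCC(=O)CC(=O)[C@@]1(C)CCC(=O)OC | intermediate
16 | prenyl bromide | CC(C)=CCBr | starting material
17 | methyl 3-[(1S,7R)-1,7-dimethyl-3-(3-methylbut-2-en-1-yl)-2,4-dioxocycloheptyl]propanoate | C[C@@H]1CCC(=O)C(CC=C(C)C)C(=O)[C@@]1(C)CCC(=O)OC | intermediate
18 | methyl 3-[(1S,7R)-3-{[(2R)-3,3-dimethyloxiran-2-yl]methyl}-1,7-dimethyl-2,4-dioxocycloheptyl]propanoate | C[C@@H]1CCC(=O)C(C[C@H]2OC2(C)C)C(=O)[C@@]1(C)CCC(=O)OC | intermediate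
19 | bis(chlorotitanocene) dialkoxide of 20 | C[C@@H]1CC[C@]2([O-])[C@@H](C[C@@H]([O-])C2(C)C)C(=O)[C@@]1(C)CCC(=O)OC.[Ti+4].[Ti+4].[Cl-].[Cl-].c1cc[cH-]c1.c1cc[cH-]c1.c1cc[cH-]c1.c1cc[cH-]c1 | intermediate
20 | cis-fused diol ester (terpenoid 1R,3R,5S,8R,9S) | C[C@@H]1CC[C@]2(O)[C@@H](C[C@@H](O)C2(C)C)C(=O)[C@@]1(C)CCC(=O)OC | intermediate
21 | trans-fused diol ester (terpenoid 1S,3R,5S,8R,9S) | C[C@@H]1CC[C@]2(O)[C@H](C[C@@H](O)C2(C)C)C(=O)[C@@]1(C)CCC(=O)OC | intermediate
22 | lithium carboxylate of 23 | C[C@@H]1CC[C@]2(O)[C@H](C[C@@H](O)C2(C)C)C(=O)[C@@]1(C)CCC(=O)[O-].[Li+] | intermediate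
23 | trans-fused diol keto acid | C[C@@H]1CC[C@]2(O)[C@H](C[C@@H](O)C2(C)C)C(=O)[C@@]1(C)CCC(=O)O | intermediate
24 | (trimethylsilyl)diazomethane | C[Si](C)(C)C=[N+]=[N-] | starting material
25 | isobutyl mixed carbonic anhydride of 23 | C[C@@H]1CC[C@]2(O)[C@H](C[C@@H](O)C2(C)C)C(=O)[C@@]1(C)CCC(=O)OC(=O)OCC(C)C | intermediate
26 | diazoketone | C[C@@H]1CC[C@]2(O)[C@H](C[C@@H](O)C2(C)C)C(=O)[C@@]1(C)CCC(=O)C=[N+]=[N-] | intermediate
27 | diethylphosphonoacetic acid | CCOP(=O)(CC(=O)O)OCC | starting material
28 | (diethoxyphosphoryl)acetoxymethyl ketone | C[C@@H]1CC[C@]2(O)[C@H](C[C@@H](O)C2(C)C)C(=O)[C@@]1(C)CCC(=O)COC(=O)CP(=O)(OCC)OCC | intermediate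
29 | CNP0077405.1 | C[C@@H]1CC[C@]2(O)[C@H](C[C@@H](O)C2(C)C)C(=O)[C@@]1(C)CCC1=CC(=O)OC1 | target

**Step count**
Total step count: 12. Longest linear sequence: 12 (steps 1 to 12 from compound 1).

**Steps most likely to fail**

Step 7 (radical closure of ring A).
- What may go wrong:
  - The tertiary C4 radical may be lost by disproportionation or hydrogen abstraction before it reaches the C5 carbonyl.
  - The C5 oxygen radical may fragment along C1–C5 in the manner of a Dowd–Beckwith ring enlargement if it is not captured quickly.
  - The metal chlorides may trigger attack of the enol oxygen on the epoxide.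
  - The facial preference may erode.
- Fallback: setting out from 18, the epoxide is isomerised with Et2Al(TMP) (TMP = 2,2,6,6-tetramethylpiperidide; one extra equivalent for the acidic C1–H) to the (3R)-allylic alcohol F1. The same C4 radical is then generated by metal-hydride hydrogen-atom transfer to the 1,1-disubstituted alkene (Fe(acac)3, PhSiH3, EtOH, 60 °C). This reductive alkene–ketone radical cyclisation is known for alkene-tethered cyclic 1,3-diones, and neither an epoxide nor a Lewis acidic titanium species is present. The route is rejoined at 20.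

Step 8 (C1 equilibration).
- What may go wrong: the equilibrium may not lie far enough on the trans side. Prolonged exposure to base may also open the C1–C5 aldol linkage, with loss of the C5 configuration on re-closure, or dehydrate it.
- Fallback: setting out from 20, exhaustive silylation (TMSOTf, Et3N, CH2Cl2) should give the bis-silyl ether C10 silyl enol ether F2, and Saegusa–Ito oxidation (Pd(OAc)2, MeCN) the C1=C2 enone F3. Hydrogenation over Pd/C must approach the flat cyclopentene from the α face because both silyloxy groups stand on the β face, so it should give the trans-fused bis-silyl ether F4 under kinetic control. Mild acid (AcOH, THF, H2O) removes the silyl groups and the route is rejoined at 21.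

Step 4 (ring expansion).
- What may go wrong: bond formation at C10 next to quaternary C9 may be so slow that ketene oligomerisation, C-acylation at C6 or loss of the silyl group takes over.
- Fallback: the same ring expansion is moved ahead of the quaternisation.
  - Setting out from 4, kinetic enolisation away from C9 (LDA, TMSCl, THF, −78 °C) should give the less substituted silyl enol ether F5, which has only a tertiary carbon beside the reacting alkene.
  - Dichloroketene addition gives the dichlorocyclobutanone F6, zinc in acetic acid the dechlorinated cyclobutanone F7, and hot aqueous acid (5R)-4,5-dimethylcycloheptane-1,3-dione F8.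
  - Acid-catalysed etherification with 2-methylpropan-1-ol (TsOH, toluene, Dean–Stark) at the less hindered C5 oxygen gives the vinylogous ester F9, whose only α′ position is C9.
  - LDA and then methyl acrylate at −78 °C (Michael addition anti to the C8 methyl) gives the quaternised vinylogous ester F10. Hydrolysis with aqueous HCl in THF returns to the route at 15.

**Further compounds**
F1 | step 7 | methyl 3-[(1S,7R)-3-[(2R)-2-hydroxy-3-methylbut-3-en-1-yl]-1,7-dimethyl-2,4-dioxocycloheptyl]propanoate | C[C@@H]1CCC(=O)C(C[C@@H](O)C(C)=C)C(=O)[C@@]1(C)CCC(=O)OC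
F2 | step 8 | 3,5-bis(trimethylsilyl) ether C10 trimethylsilyl enol ether of 20 | C[C@@H]1CC[C@]2(O[Si](C)(C)C)C(C[C@@H](O[Si](C)(C)C)C2(C)C)=C(O[Si](C)(C)C)[C@@]1(C)CCC(=O)OC
F3 | step 8 | C1=C2 enone, 3,5-bis(trimethylsilyl) ether | C[C@@H]1CC[C@]2(O[Si](C)(C)C)C(=C[C@@H](O[Si](C)(C)C)C2(C)C)C(=O)[C@@]1(C)CCC(=O)OC
F4 | step 8 | 3,5-bis(trimethylsilyl) ether of 21 | C[C@@H]1CC[C@]2(O[Si](C)(C)C)[C@H](C[C@@H](O[Si](C)(C)C)C2(C)C)C(=O)[C@@]1(C)CCC(=O)OC
F5 | step 4 | {[(4R)-4,5-dimethylcyclopent-1-en-1-yl]oxy}trimethylsilane | C[C@@H]1CC=C(O[Si](C)(C)C)C1C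
F6 | step 4 | (3R)-7,7-dichloro-2,3-dimethyl-1-(trimethylsilyloxy)bicyclo[3.2.0]heptan-6-one | C[C@@H]1CC2C(=O)C(Cl)(Cl)C2(O[Si](C)(C)C)C1C
F7 | step 4 | (3R)-2,3-dimethyl-1-(trimethylsilyloxy)bicyclo[3.2.0]heptan-6-one | C[C@@H]1CC2C(=O)CC2(O[Si](C)(C)C)C1C
F8 | step 4 | (5R)-4,5-dimethylcycloheptane-1,3-dione | C[C@@H]1CCC(=O)CC(=O)C1C
F9 | step 4 | (6R)-6,7-dimethyl-3-(2-methylpropoxy)cyclohept-2-en-1-one | C[C@@H]1CCC(OCC(C)C)=CC(=O)C1C
F10 | step 4 | methyl 3-[(1S,7R)-1,7-dimethyl-4-(2-methylpropoxy)-2-oxocyclohept-3-en-1-yl]propanoate | C[C@@H]1CCC(OCC(C)C)=CC(=O)[C@@]1(C)CCC(=O)OC
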